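Remark 1: atoms keep the numbering of the target chain, C1 (CHBr) to C8 (CH2Cl), in every intermediate.
Remark 2: the antipode of trans-2,5-diphenylpyrrolidine in step 8 is chosen on the steric enamine model (chlorine enters anti to the phenyl group flanking the enamine carbon); should induction run the other way, the mirror-image catalyst is used.
Remark 3: a CIP check shows that 5 must be 2R,3R (hence D-(−)-tartrate), 6 is then 2S,3R and 9 is 2R,3R, so these structures stand; the cyclic carbonate of Alternative 1 needs the opposite configuration at C4 (A2, not A1), as argued there.

## Structural features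

The target is an acyclic C10 halogenated monoterpene: an eight-carbon chain with methyl branches on C3 and C7 and one ring, the C3–C4 oxirane. C1=C2 is a Z-1-bromo-2-chloroalkene bonded directly to the quaternary oxirane carbon C3. C4 is linked through the C5 methylene to the secondary carbinol C6, which is flanked by the fully substituted C7 bearing bromine, a methyl group and the chloromethyl carbon C8. The four stereocentres form two contiguous pairs, C3/C4 (3R,4S; haloalkene and C5 trans on the oxirane) and C6/C7 (6R,7R), separated by one methylene, so each pair needs its own controlling element. The fragile groups are the C6–OH/C7–Br bromohydrin (closes to an oxirane with any base), the tertiary bromide (ionisation, elimination), the trisubstituted oxirane (acid) and the dihaloalkene (geometry). The real difficulty is the C6(OH)–C7(Br)(CH3)–C8H2Cl array: bromine sits on the more substituted and chlorine on the less substituted carbon, the reverse of alkene bromochlorination, and the tertiary bromide has a defined configuration. The key step uses the fact that C7 is bonded both to the oxygen-bearing C6 and to the halomethyl carbon C8: in a C6–C7 oxirane with bromine on C8, that bromine can displace the C7–O bond from the rear and pass C8 on to chloride.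

## Logic of the disconnections

23 from 22. Bond cut: O–Si at C6. The hydroxyl is unmasked last, because a free C6–OH beside the C7 bromide closes to an oxirane under any base. The gain is that acetylide and Grignard steps become permissible. The forward step must cleave silicon without base and without acid strong enough to open the C3–C4 oxirane.

22 from 21. Bonds cut: C2–Cl and C1–H. The Z-dihaloalkene is the anti adduct of HCl to a 1-bromoalkyne, so the alkene geometry and the C2 chlorine reduce to a linear alkyne. The forward step needs chloride at C2 only, anti addition only, and survival of oxirane, silyl ether and tertiary bromide in a chloride/acetic acid medium.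

21 from 20. Bond cut: C1–Br, exchanged for C1–Si. The silyl cap arrives with the acetylide that forms C2–C3 and is the direct precursor of the bromide. The forward step needs bromination at the alkyne terminus without ionising the C7 bromide.

20 from 16 and 17. Bonds cut: C2–C3 and C4–O. Two contiguous stereocentres become one C–Cl centre that directs the other, and the quaternary carbon and the ring come from a ketone and a purchased alkyne. The forward step needs attack on the ketone face predicted by the Cornforth model and clean rear-side closure at C4.

16 from 15, and 15 from 13 and 14. Bond cut: C3–CH3, after adjusting the oxidation level at C3. The ketone becomes an aldehyde, the carbonyl class for which catalytic enantioselective α-chlorination is dependable. Addition and oxidation must not epimerise C4.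

13 from 12. Bond cut: C4–Cl. The C4 centre is set by a catalyst and not by the distant C6/C7 pair. The forward step needs catalyst control and immediate use of the labile chloro aldehyde.

12 from 10, and 10 from 9. Bonds cut: C3=O back to a C3=CH2 alkene (one carbon restored), then O–Si at C6. The aldehyde is stored as an inert terminal alkene through the halogen-shift step. The forward steps need ozonolysis beside alkyl halides and silylation of a bromohydrin without base-induced closure.

9 from 6. Bonds cut: C7–Br and C8–Cl (bromine returned to C8, oxygen returned to C7 as a C6–C7 oxirane). The anti-Markovnikov halogen pattern and the tertiary C–Br centre are traded for an epoxide whose two centres come from a reliable catalytic epoxidation. The forward step needs bromine participation at C7 with inversion and chloride capture at C8.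

6 from 5, and 5 from 4. Bonds cut: C8–Br (back to C8–OH), then the two oxirane C–O bonds. The result is an achiral allylic alcohol. The forward steps need a neutral bromination that spares the oxirane and an epoxidation that gives the 2R,3R series and ignores the terminal alkene.

4 from 3, and 3 from 1 and 2. Bonds cut: the ester oxidation level at C8, then C6=C7. The result is two purchased compounds. The forward step needs E geometry at the trisubstituted alkene, because it becomes the relative configuration of C6 and C7.

## Other disconnections considered

Alternative 1: carbene addition and electrocyclic opening.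
- **Cut:** the C3–O bond and, retrosynthetically, a C1–C3 bond, so the haloalkene carbinol is traced to the gem-dichlorocyclopropane A3, made by adding dichlorocarbene across a bromine-bearing C1=C3 double bond.
- **Forward key step:** AgBF4 removes one chloride from C2 of A3 and disrotatory cleavage of C1–C3 gives a 2-chloroallyl cation. The carbonyl oxygen of the tert-butyl carbonate on C4 captures C3 with loss of isobutene. C3–O, the C1=C2 alkene and a 1,3-dioxolan-2-one form together (A1 if C3 and C4 are written with the descriptors of the target's oxirane).
- **In favour:** the Z geometry follows from torquoselection, since bromine turns outward because the inward position is already contested by a C3 substituent. No alkyne or palladium is needed, and the tertiary C3–O bond is made without a ketone addition.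
- **Against:**
  - The C3 configuration relative to C4 would rest only on the rotamer population of the cation at capture.
  - An oxirane can be closed from the C3/C4 dioxygenated array only by displacing an activated C4 oxygen with the C3 oxygen, which inverts C4. A1 would therefore put C5 and the haloalkene on the same side of the oxirane; the carbonate that maps onto the target is the C4 epimer A2, and the carbinol centre of A3 must be chosen accordingly.
  - Closing the oxirane then costs hydrolysis, sulfonylation and base treatment.
  - The product ends at a C6 silyl ether, so the C6–C8 bromochlorohydrin is not addressed.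
- **Comparison:** on haloalkene geometry the alternative is the better plan, because a stereospecific pericyclic step replaces a palladium-catalysed addition beside an oxirane. On the C3/C4 pair the chosen plan is firmer. On C6–C8 the alternative has no answer, and it would be longer.

Alternative 2: alkynylation of a chloro ketone with oxirane closure.
- **Cut:** C2–C3 and C4–O.
- **Forward key step:** lithium trimethylsilylacetylide attacks the C3 carbonyl of the α-chloro ketone 16 in the Cornforth sense and the alkoxide displaces the C4 chloride, giving the silylalkynyl oxirane A4.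
- **In favour:** the reaction type is well established; it makes the quaternary centre and the ring in one flask and relays C4 to C3 by substrate control.
- **Against, as the centre of the strategy:** A4 already contains the complete C6–C8 array, so the disconnection presupposes a solution to the hardest problem.
- **Comparison:** this operation is a component of the chosen plan, not a rival (it is step 11, and A4 is the same compound as 20). As a single step it is better founded mechanistically than the halogen shift. In structure it solves the easier stereo pair, and step economy is identical over this stretch.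

Alternative 3: asymmetric 5-exo bromolactonisation.
- **Cut:** C7–Br and the lactone C6–O bond across a C6=C7 double bond; the precursor is the achiral acid A6.
- **Forward key step:** N-bromosuccinimide with (DHQ)2PHAL or (DHQD)2PHAL, whichever of the two pseudo-enantiomers selects for the (R,R)-product, forms a bromiranium ion on the E alkene and the carboxylate closes 5-exo onto C6 anti to bromine, giving lactone A5.
- **In favour:** one catalytic operation sets C6 and C7, and E geometry with anti addition gives the right relative configuration. Chlorine is on C8 from the start and the lactone keeps the C6 oxygen acylated. The array is reached in fewer steps and without an unprecedented rearrangement; on these points the alternative is the better one.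
- **Against:**
  - A trisubstituted alkene normally takes the nucleophile at its more substituted carbon, so 6-endo attack at C7 competes; the allylic chlorine lowers this preference but may not reverse it.
  - These catalysts are established for 1,1-disubstituted and aryl-substituted alkenoic acids, not for trialkyl alkenes.
  - The quinuclidine nitrogen can be alkylated by the allylic chloride.
  - The lactone must later be opened and turned into the C3 methyl ketone while the liberated C6 oxygen is protected before it attacks C7.
- **Comparison:** both plans create C6–O and C7–Br anti to each other. The chosen plan takes absolute configuration from a dependable tartrate-controlled epoxidation; the alternative takes it from a catalyst outside its proven substrate class. Mechanistically they are equals in kind, each resting on one regiochemical decision at a bromiranium ion. The alternative is shorter up to the halohydrin but loses part of that lead in lactone opening and reprotection.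

Key step: step 5

Step 1
Reactants: 1 pent-4-enal; 2 ethyl 2-(triphenylphosphoranylidene)propanoate
Product: 3 ethyl (2E)-2-methylhepta-2,6-dienoate
Conditions: CH2Cl2, 0 → 23 °C
Reagents that add atoms: none
Why: Wittig olefination with a stabilised α-methyl ylide; reversible oxaphosphetane formation should favour the E enoate, the geometry that later becomes the relative configuration of C6 and C7.

Step 2
Reactants: 3 ethyl (2E)-2-methylhepta-2,6-dienoate
Product: 4 (2E)-2-methylhepta-2,6-dien-1-ol
Conditions: iBu2AlH, CH2Cl2, −78 → 0 °C; aq. KNaC4H4O6 (potassium sodium tartrate)
Reagents that add atoms: none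
Why: DIBAL-H reduces the conjugated ester by 1,2-hydride delivery at low temperature and leaves both alkenes and the E geometry untouched.

Step 3
Reactants: 4 (2E)-2-methylhepta-2,6-dien-1-ol
Product: 5 [(2R,3R)-3-(but-3-en-1-yl)-2-methyloxiran-2-yl]methanol
Conditions: Ti(OiPr)4 (10 mol %), D-(−)-diethyl tartrate (12 mol %), tBuOOH, 4 Å molecular sieves, CH2Cl2, −20 °C
Reagents that add atoms: tert-butyl hydroperoxide, CC(C)(C)OO
Why: Sharpless asymmetric epoxidation: only the allylic alkene is held on titanium through the alkoxide, so the terminal alkene is ignored; with D-(−)-diethyl tartrate oxygen should reach the face that gives the 2R,3R epoxy alcohol, setting C6 (R) and the C7–O bond that bromine later displaces.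

Step 4
Reactants: 5 [(2R,3R)-3-(but-3-en-1-yl)-2-methyloxiran-2-yl]methanol
Product: 6 (2S,3R)-2-(bromomethyl)-3-(but-3-en-1-yl)-2-methyloxirane
Conditions: CBr4, PPh3, CH2Cl2, 0 °C
Reagents that add atoms: carbon tetrabromide, BrC(Br)(Br)Br
Why: Appel bromination of the primary alcohol through an alkoxyphosphonium ion under neutral conditions; displacement occurs at C8 only, so both oxirane centres keep their geometry (the C7 descriptor becomes S only because CH2Br outranks C6).

Step 5
Reactants: 6 (2S,3R)-2-(bromomethyl)-3-(but-3-en-1-yl)-2-methyloxirane
Product: 9 (2R,3R)-2-bromo-1-chloro-2-methylhept-6-en-3-ol, via bromiranium titanate 7 (not isolated), via titanium alkoxide 8 (not isolated)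
Conditions: 6 added to ClTi(OiPr)3 (1.5 equiv), CH2Cl2, −20 → 0 °C; aq. tartaric acid
Reagents that add atoms: chlorotitanium triisopropoxide, CC(C)O[Ti](Cl)(OC(C)C)OC(C)C
Why: Proposed new method: coordination of the oxirane oxygen to ClTi(OiPr)3 weakens the C7–O bond, and the C8 bromine, antiperiplanar to that bond in the reactive rotamer, displaces it from the rear to give bromiranium titanate 7, whose metal-bound chloride then attacks C8 anti to bromine, leaving the tertiary C7–Br bond, the primary C8–Cl bond and titanium alkoxide 8. The closest known reaction types are neighbouring-bromine participation in the ionisation of β-bromo alcohol derivatives, which gives configurationally defined bromiranium ions, and the opening of trisubstituted oxiranes by chlorotitanium alkoxides; a 1,2-bromine shift triggered by oxirane opening with chloride capture at the vacated carbon has not been shown. No ring is closed in the product: the transient three-membered bromiranium ring forms by 3-exo-tet attack of bromine on C7 and is opened again in the same flask. The new stereocentre C7 is controlled by the oxirane itself, since rear-side entry of bromine inverts C7 (7R), while C6 keeps its oxygen and configuration (6R). Three selectivities are needed: cleavage of C7–O and not C6–O, secured because bromine can assist only at C7, which is also the tertiary terminus; inversion at C7, secured by the bridging geometry; and chloride capture at C8 and not C7, favoured by the unhindered primary carbon, by a six-membered delivery path from the titanate on the C6 oxygen and by the electron-withdrawing C6–O bond that disfavours charge at C7. The monosubstituted alkene is a poor partner for bromonium transfer or cation capture, and inverse addition keeps chloride in excess. The quench is mildly acidic and base is avoided throughout, because the free bromohydrin would close to a C6–C7 oxirane.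

Step 6
Reactants: 9 (2R,3R)-2-bromo-1-chloro-2-methylhept-6-en-3-ol
Product: 10 triethyl{[(2R,3R)-2-bromo-1-chloro-2-methylhept-6-en-3-yl]oxy}silane
Conditions: Et3SiOTf, 2,6-lutidine, CH2Cl2, −78 °C
Reagents that add atoms: triethylsilyl trifluoromethanesulfonate, CC[Si](CC)(CC)OS(=O)(=O)C(F)(F)F
Why: Silylation of the hindered secondary alcohol with a silyl triflate; 2,6-lutidine is too weak and hindered to generate the alkoxide, so the bromohydrin should not close, and the triethylsilyl ether then blocks that closure in every later basic step.

Step 7
Reactants: 10 triethyl{[(2R,3R)-2-bromo-1-chloro-2-methylhept-6-en-3-yl]oxy}silane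
Product: 12 (4R,5R)-5-bromo-6-chloro-5-methyl-4-(triethylsilyloxy)hexanal, via ozonide 11 (not isolated)
Conditions: O3, CH2Cl2, −78 °C; then PPh3, −78 → 23 °C
Reagents that add atoms: ozone, [O-][O+]=O
Why: Ozonolysis of the only alkene with reductive cleavage of ozonide 11 gives the C3 aldehyde; alkyl halides and the silyl ether are inert to ozone at −78 °C.

Step 8
Reactants: 12 (4R,5R)-5-bromo-6-chloro-5-methyl-4-(triethylsilyloxy)hexanal
Product: 13 (2R,4R,5R)-5-bromo-2,6-dichloro-5-methyl-4-(triethylsilyloxy)hexanal
Conditions: N-chlorosuccinimide, (2S,5S)-2,5-diphenylpyrrolidine (10 mol %), CH2Cl2, 0 °C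
Reagents that add atoms: N-chlorosuccinimide, O=C1CCC(=O)N1Cl
Why: Enamine-catalysed α-chlorination of an aldehyde: the C2-symmetric amine forms the E-enamine and shields one face, so chlorine should enter C4 under catalyst control (4R in chain numbering, 2R in the aldehyde name), the C6 centre two atoms away having little influence; the labile product is used at once.

Step 9
Reactants: 13 (2R,4R,5R)-5-bromo-2,6-dichloro-5-methyl-4-(triethylsilyloxy)hexanal; 14 methylmagnesium bromide
Product: 15 (2RS,3R,5R,6R)-6-bromo-3,7-dichloro-6-methyl-5-(triethylsilyloxy)heptan-2-ol
Conditions: Et2O, −78 °C; aq. NH4Cl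
Reagents that add atoms: none
Why: Grignard addition to the aldehyde at −78 °C outruns enolisation, so C4 should keep its configuration; the new C3 carbinol centre forms as a mixture and is erased in step 10.

Step 10
Reactants: 15 (2RS,3R,5R,6R)-6-bromo-3,7-dichloro-6-methyl-5-(triethylsilyloxy)heptan-2-ol
Product: 16 (3R,5R,6R)-6-bromo-3,7-dichloro-6-methyl-5-(triethylsilyloxy)heptan-2-one
Conditions: Dess–Martin periodinane, CH2Cl2, 0 → 23 °C
Reagents that add atoms: none
Why: Dess–Martin oxidation under non-basic conditions converts both C3 epimers into one α-chloro ketone without enolising C4 and without touching the silyl ether or the halides.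

Step 11
Reactants: 16 (3R,5R,6R)-6-bromo-3,7-dichloro-6-methyl-5-(triethylsilyloxy)heptan-2-one; 17 trimethylsilylacetylene
Product: 20 (3S,4S,6R,7R)-7-bromo-8-chloro-3,4-epoxy-3,7-dimethyl-6-(triethylsilyloxy)-1-(trimethylsilyl)oct-1-yne, via lithium trimethylsilylacetylide 18 (not isolated), via lithium chlorohydrin alkoxide 19 (not isolated)
Conditions: 17, nBuLi, THF, −78 °C; 16, −78 °C; then → 23 °C
Reagents that add atoms: none
Why: Cornforth-controlled 1,2-addition of acetylide 18 to the α-chloro ketone (C=O and C–Cl dipoles opposed, attack past the C4 hydrogen) should give anti alkoxide 19, which on warming displaces chloride at C4 from the rear (3-exo-tet); C3 is thus set by C4 and C4 is inverted, so the alkyne and C5 end up trans on the oxirane (3S,4S here; the C3 descriptor becomes R once C2 bears chlorine).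

Step 12
Reactants: 20 (3S,4S,6R,7R)-7-bromo-8-chloro-3,4-epoxy-3,7-dimethyl-6-(triethylsilyloxy)-1-(trimethylsilyl)oct-1-yne
Product: 21 (3S,4S,6R,7R)-1,7-dibromo-8-chloro-3,4-epoxy-3,7-dimethyl-6-(triethylsilyloxy)oct-1-yne
Conditions: N-bromosuccinimide, AgNO3 (10 mol %), acetone, 23 °C, dark
Reagents that add atoms: N-bromosuccinimide, O=C1CCC(=O)N1Br
Why: Silver-catalysed bromodesilylation of an alkynylsilane through a silver acetylide; with catalytic monovalent silver the C7 bromide, deactivated towards ionisation by the neighbouring C–Cl and C–O bonds, should survive.

Step 13
Reactants: 21 (3S,4S,6R,7R)-1,7-dibromo-8-chloro-3,4-epoxy-3,7-dimethyl-6-(triethylsilyloxy)oct-1-yne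
Product: 22 (1Z,3R,4S,6R,7R)-1,7-dibromo-2,8-dichloro-3,4-epoxy-3,7-dimethyl-6-(triethylsilyloxy)oct-1-ene
Conditions: Pd(OAc)2 (5 mol %), LiCl, AcOH, 23 °C
Reagents that add atoms: lithium chloride, [Li+].[Cl-]
Why: Palladium-catalysed hydrochlorination of a 1-bromoalkyne: chloride adds to C2 anti to divalent palladium on C1 (trans-chloropalladation) and protonolysis of the C–Pd bond with retention puts hydrogen trans to chlorine, hence bromine cis to chlorine (1Z); the electron-poor, hindered oxirane is expected to outlast the weakly acidic chloride medium at room temperature.

Step 14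
Reactants: 22 (1Z,3R,4S,6R,7R)-1,7-dibromo-2,8-dichloro-3,4-epoxy-3,7-dimethyl-6-(triethylsilyloxy)oct-1-ene
Product: 23 (1Z,3R,4S,6R,7R)-1,7-dibromo-2,8-dichloro-3,4-epoxy-3,7-dimethyloct-1-en-6-ol
Conditions: HF·pyridine, pyridine, THF, 0 °C
Reagents that add atoms: none
Why: Fluoride cleavage of the triethylsilyl ether with pyridine-buffered HF: no alkoxide is formed, so the C6–OH/C7–Br pair cannot close, and the oxirane, deactivated by the dihalovinyl group, should resist the buffered acid.

Compound list

1 | pent-4-enal | C=CCCC=O | starting material
2 | ethyl 2-(triphenylphosphoranylidene)propanoate | CCOC(=O)C(C)=P(c1ccccc1)(c1ccccc1)c1ccccc1 | starting material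
3 | ethyl (2E)-2-methylhepta-2,6-dienoate | C=CCC/C=C(\C)C(=O)OCC | intermediate
4 | (2E)-2-methylhepta-2,6-dien-1-ol | C=CCC/C=C(\C)CO | intermediate
5 | [(2R,3R)-3-(but-3-en-1-yl)-2-methyloxiran-2-yl]methanol | C[C@]1(CO)O[C@@H]1CCC=C | intermediate
6 | (2S,3R)-2-(bromomethyl)-3-(but-3-en-1-yl)-2-methyloxirane | C[C@]1(CBr)O[C@@H]1CCC=C | intermediate
7 | bromiranium titanate (not isolated): C7–C8 bromiranium ion, bromine anti to the former C7–O bond, paired with the chlorotriisopropoxytitanate on the C6 oxygen | C[C@]1(C[Br+]1)[C@H](O[Ti-](Cl)(OC(C)C)(OC(C)C)OC(C)C)CCC=C | intermediate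
8 | titanium alkoxide (not isolated): triisopropoxytitanium (2R,3R)-2-bromo-1-chloro-2-methylhept-6-en-3-olate | C[C@](Br)(CCl)[C@H](O[Ti](OC(C)C)(OC(C)C)OC(C)C)CCC=C | intermediate
9 | (2R,3R)-2-bromo-1-chloro-2-methylhept-6-en-3-ol | C[C@](Br)(CCl)[C@H](O)CCC=C | intermediate
10 | triethyl{[(2R,3R)-2-bromo-1-chloro-2-methylhept-6-en-3-yl]oxy}silane | C[C@](Br)(CCl)[C@H](O[Si](CC)(CC)CC)CCC=C | intermediate
11 | ozonide (not isolated): 3-[(3R,4R)-4-bromo-5-chloro-4-methyl-3-(triethylsilyloxy)pentyl]-1,2,4-trioxolane, ring carbon unassigned | C[C@](Br)(CCl)[C@H](O[Si](CC)(CC)CC)CCC1OCOO1 | intermediate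
12 | (4R,5R)-5-bromo-6-chloro-5-methyl-4-(triethylsilyloxy)hexanal | C[C@](Br)(CCl)[C@H](O[Si](CC)(CC)CC)CCC=O | intermediate
13 | (2R,4R,5R)-5-bromo-2,6-dichloro-5-methyl-4-(triethylsilyloxy)hexanal | C[C@](Br)(CCl)[C@H](O[Si](CC)(CC)CC)C[C@@H](Cl)C=O | intermediate
14 | methylmagnesium bromide | C[Mg]Br | starting material
15 | (2RS,3R,5R,6R)-6-bromo-3,7-dichloro-6-methyl-5-(triethylsilyloxy)heptan-2-ol (both C2 epimers) | C[C@](Br)(CCl)[C@H](O[Si](CC)(CC)CC)C[C@@H](Cl)C(C)O | intermediate
16 | (3R,5R,6R)-6-bromo-3,7-dichloro-6-methyl-5-(triethylsilyloxy)heptan-2-one | C[C@](Br)(CCl)[C@H](O[Si](CC)(CC)CC)C[C@@H](Cl)C(C)=O | intermediate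
17 | trimethylsilylacetylene (ethynyltrimethylsilane) | C#C[Si](C)(C)C | starting material
18 | lithium trimethylsilylacetylide (not isolated) | [Li]C#C[Si](C)(C)C | intermediate
19 | lithium chlorohydrin alkoxide (not isolated): lithium (3S,4R,6R,7R)-7-bromo-4,8-dichloro-3,7-dimethyl-6-(triethylsilyloxy)-1-(trimethylsilyl)oct-1-yn-3-olate | C[C@](Br)(CCl)[C@H](O[Si](CC)(CC)CC)C[C@@H](Cl)[C@@](C)(O[Li])C#C[Si](C)(C)C | intermediate
20 | (3S,4S,6R,7R)-7-bromo-8-chloro-3,4-epoxy-3,7-dimethyl-6-(triethylsilyloxy)-1-(trimethylsilyl)oct-1-yne | C[C@](Br)(CCl)[C@H](O[Si](CC)(CC)CC)C[C@@H]1O[C@@]1(C)C#C[Si](C)(C)C | intermediate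
21 | (3S,4S,6R,7R)-1,7-dibromo-8-chloro-3,4-epoxy-3,7-dimethyl-6-(triethylsilyloxy)oct-1-yne | C[C@](Br)(CCl)[C@H](O[Si](CC)(CC)CC)C[C@@H]1O[C@@]1(C)C#CBr | intermediate
22 | (1Z,3R,4S,6R,7R)-1,7-dibromo-2,8-dichloro-3,4-epoxy-3,7-dimethyl-6-(triethylsilyloxy)oct-1-ene | C[C@](Br)(CCl)[C@H](O[Si](CC)(CC)CC)C[C@@H]1O[C@@]1(C)/C(Cl)=C/Br | intermediate
23 | (1Z,3R,4S,6R,7R)-1,7-dibromo-2,8-dichloro-3,4-epoxy-3,7-dimethyloct-1-en-6-ol | C[C@](Br)(CCl)[C@H](O)C[C@@H]1O[C@@]1(C)/C(Cl)=C/Br | target

Total step count: 14. Longest linear sequence: 14 steps (1 to 23); 2, 14 and 17 are purchased and enter in single steps.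

Least certain steps

Step 5 (key step, proposed new method). The most likely failure is delivery of chloride to C7 instead of C8, by collapse of the bromiranium titanate at its more substituted carbon or by direct opening of the oxirane, because positive charge in an unsymmetrical bromiranium ion concentrates on the tertiary carbon. Sluggish ionisation with this weak Lewis acid is a second possibility. The fallback uses known reaction types, sets out from 5 and returns at 9. Appel chlorination of 5 (N-chlorosuccinimide, PPh3, CH2Cl2, 0 °C) should give (2S,3R)-3-(but-3-en-1-yl)-2-(chloromethyl)-2-methyloxirane F1, in which C8 already carries chlorine. Acid-mediated bromide opening of F1 (48 % aq. HBr, CHCl3, −20 °C), the ordinary anti opening of a trisubstituted oxirane at its more substituted carbon, would then place bromine on C7 with inversion and free the C6 hydroxyl, giving 9. The price is weaker regiocontrol (competing attack at C6), to be met by chromatographic separation.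

Step 11. The most likely failure is insufficient face selection at the methyl ketone, which differentiates its faces less sharply than an aldehyde, or base-induced elimination at the tertiary bromide while the lithium alkoxide is warmed to close the ring. The fallback sets out from 16 and returns at 20. The addition is quenched at −78 °C with acetic acid to isolate (3S,4R,6R,7R)-7-bromo-4,8-dichloro-3,7-dimethyl-6-(triethylsilyloxy)-1-(trimethylsilyl)oct-1-yn-3-ol F2. F2 is freed from its C3 epimer by chromatography and closed in a separate operation (NaH, THF, 0 °C) to 20.

Step 13. The most likely failure is opening of the oxirane by chloride in acetic acid, or attack of the oxirane oxygen on the palladium-activated alkyne, before chloropalladation is complete; chloride attack at C2 is also slowed by the adjacent quaternary carbon. The fallback sets out from 16 and returns at 22, and completes the haloalkene before the oxirane exists.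
- The chlorohydrin F2 (made from 16 as in the fallback for step 11) is bromodesilylated (N-bromosuccinimide, AgNO3 10 mol %, acetone) to (3S,4R,6R,7R)-1,7-dibromo-4,8-dichloro-3,7-dimethyl-6-(triethylsilyloxy)oct-1-yn-3-ol F3.
- F3 is hydrochlorinated (Pd(OAc)2, LiCl, AcOH) to (1Z,3R,4R,6R,7R)-1,7-dibromo-2,4,8-trichloro-3,7-dimethyl-6-(triethylsilyloxy)oct-1-en-3-ol F4.
- F4 is closed with K2CO3 in MeOH at 0 °C to 22.

This order adds one step and exposes a free tertiary alcohol to the silver salt, which is why it is held in reserve.

Step 12. The most likely failure is silver-assisted ionisation of the tertiary C7 bromide, followed by elimination or capture, since monovalent silver is halophilic even though the flanking C–Cl and C–O bonds retard it. The silver-free fallback sets out from 20 and returns at 21. Protodesilylation (K2CO3, MeOH, 0 °C) should give (3S,4S,6R,7R)-7-bromo-8-chloro-3,4-epoxy-3,7-dimethyl-6-(triethylsilyloxy)oct-1-yne F5. Base-mediated electrophilic bromination of the terminal alkyne (N-bromosuccinimide, DBU, MeCN, 0 °C) would then give 21.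

## Further compounds

F1 | step 5 | (2S,3R)-3-(but-3-en-1-yl)-2-(chloromethyl)-2-methyloxirane | C[C@]1(CCl)O[C@@H]1CCC=C
F2 | step 11 | (3S,4R,6R,7R)-7-bromo-4,8-dichloro-3,7-dimethyl-6-(triethylsilyloxy)-1-(trimethylsilyl)oct-1-yn-3-ol | C[C@](Br)(CCl)[C@H](O[Si](CC)(CC)CC)C[C@@H](Cl)[C@@](C)(O)C#C[Si](C)(C)C
F3 | step 13 | (3S,4R,6R,7R)-1,7-dibromo-4,8-dichloro-3,7-dimethyl-6-(triethylsilyloxy)oct-1-yn-3-ol | C[C@](Br)(CCl)[C@H](O[Si](CC)(CC)CC)C[C@@H](Cl)[C@@](C)(O)C#CBr
F4 | step 13 | (1Z,3R,4R,6R,7R)-1,7-dibromo-2,4,8-trichloro-3,7-dimethyl-6-(triethylsilyloxy)oct-1-en-3-ol | C[C@](Br)(CCl)[C@H](O[Si](CC)(CC)CC)C[C@@H](Cl)[C@@](C)(O)/C(Cl)=C/Br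
F5 | step 12 | (3S,4S,6R,7R)-7-bromo-8-chloro-3,4-epoxy-3,7-dimethyl-6-(triethylsilyloxy)oct-1-yne | C[C@](Br)(CCl)[C@H](O[Si](CC)(CC)CC)C[C@@H]1O[C@@]1(C)C#C
A1 | alternative 1 | (4R,5S)-4-[(Z)-2-bromo-1-chloroethenyl]-5-[2-(tert-butyldiphenylsilyloxy)ethyl]-4-methyl-1,3-dioxolan-2-one | CC(C)(C)[Si](c1ccccc1)(c1ccccc1)OCC[C@@H]1OC(=O)O[C@@]1(C)/C(Cl)=C/Br
A2 | alternative 1 | (4R,5R)-4-[(Z)-2-bromo-1-chloroethenyl]-5-[2-(tert-butyldiphenylsilyloxy)ethyl]-4-methyl-1,3-dioxolan-2-one | CC(C)(C)[Si](c1ccccc1)(c1ccccc1)OCC[C@H]1OC(=O)O[C@@]1(C)/C(Cl)=C/Br
A3 | alternative 1 | tert-butyl 1-(3-bromo-2,2-dichloro-1-methylcyclopropyl)-3-(tert-butyldiphenylsilyloxy)propyl carbonate, carbinol centre as in A2, bromine cis to the carbinol branch, one carbene-face diastereomer shown | CC(C)(C)[Si](c1ccccc1)(c1ccccc1)OCC[C@@H](OC(=O)OC(C)(C)C)[C@@]2(C)[C@@H](Br)C2(Cl)Cl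
A4 | alternative 2 | (3S,4S,6R,7R)-7-bromo-8-chloro-3,4-epoxy-3,7-dimethyl-6-(triethylsilyloxy)-1-(trimethylsilyl)oct-1-yne | C[C@](Br)(CCl)[C@H](O[Si](CC)(CC)CC)C[C@@H]1O[C@@]1(C)C#C[Si](C)(C)C
A5 | alternative 3 | (5R)-5-[(2R)-2-bromo-1-chloropropan-2-yl]oxolan-2-one | C[C@](Br)(CCl)[C@H]1CCC(=O)O1
A6 | alternative 3 | (4E)-6-chloro-5-methylhex-4-enoic acid | OC(=O)CC/C=C(\C)CCl
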